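Ring A of the target (the acylphloroglucinol ring) bears oxygen on C2′, C4′ and C6′ and carbon substituents on C1′ (the CH2 bridge to C8 of the chromanone), C3′ (methyl) and C5′ (isobutyryl). This alternating pattern is built in one operation by a cyclobutenone–siloxyalkyne benzannulation. A 3-benzyloxycyclobutenone carrying the fully protected chromanonylmethyl group on C2 is heated with 1-(triisopropylsilyloxy)propyne, which forges C3′–C4′ and C1′–C2′, closes ring A and leaves C5′ as the only unsubstituted ring carbon. The precursor comes from a chromanone-8-carbaldehyde and cyclobutane-1,3-dione by reductive alkylation. Desilylation, acylation at C5′ and hydrogenolysis finish the synthesis.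

Key step: step 8

Remark: the target has no stereocentre, so no step has to set configuration; ring A is numbered C1′ (bridge carbon) to C6′, and the chromanone keeps its usual numbering (O1, C2 to C8a).

Step 1
Reactants: 1 2-methylphloroglucinol; 2 3-methylbut-2-enoic acid
Product: 4 5,7-dihydroxy-2,2,6-trimethylchroman-4-one, via aryl enone 3 (not isolated)
Conditions: MeSO3H, P2O5, 70 °C
Reagents that add atoms: none
Why: Friedel–Crafts acylation at one of the two equivalent free ring carbons and acid-promoted oxa-Michael closure through the less hindered ortho hydroxyl (the one para to the methyl group) should give the 6-methyl chromanone, and any 8-methyl isomer from closure through the other ortho hydroxyl is to be removed here by chromatography, with the constitution checked by HMBC before material is carried on.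

Step 2
Reactants: 4 5,7-dihydroxy-2,2,6-trimethylchroman-4-one
Product: 6 5,7-dihydroxy-2,2,6-trimethyl-4-oxochromane-8-carbaldehyde, via iminium salt 5 (not isolated)
Conditions: POCl3, DMF, EtOAc, 0 °C to rt; then H2O, 60 °C
Reagents that add atoms: N,N-dimethylformamide CN(C)C=O; water O
Why: Vilsmeier–Haack formylation should go to C8, the only unsubstituted ring carbon, which is activated by O1 and the 7-hydroxyl (ortho) and by the 5-hydroxyl (para), and the iminium salt is hydrolysed on aqueous work-up.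

Step 3
Reactants: 6 5,7-dihydroxy-2,2,6-trimethyl-4-oxochromane-8-carbaldehyde
Product: 7 5,7-bis(benzyloxy)-2,2,6-trimethyl-4-oxochromane-8-carbaldehyde
Conditions: BnBr, K2CO3, Bu4NI (cat.), DMF, 50 °C
Reagents that add atoms: benzyl bromide BrCc1ccccc1
Why: Williamson etherification with excess halide in DMF should alkylate both hydrogen-bonded phenols, so that no free hydroxyl remains to trap ketenes or to cyclise onto the dione later.

Step 4
Reactants: 8 3-ethoxycyclobut-2-en-1-one
Product: 9 cyclobutane-1,3-dione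
Conditions: 2 M HCl (aq), rt; used freshly
Reagents that add atoms: water O
Why: Acid-catalysed hydrolysis of the vinylogous ester (addition–elimination at C3) is the standard access to this dione, which is prepared fresh because it does not keep well.

Step 5
Reactants: 7 5,7-bis(benzyloxy)-2,2,6-trimethyl-4-oxochromane-8-carbaldehyde; 9 cyclobutane-1,3-dione
Product: 11 3-hydroxy-2-{[5,7-bis(benzyloxy)-2,2,6-trimethyl-4-oxochroman-8-yl]methyl}cyclobut-2-en-1-one (enol form of the 2-substituted cyclobutane-1,3-dione), via alkylidene dione 10 (not isolated)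
Conditions: Hantzsch ester (diethyl 2,6-dimethyl-1,4-dihydropyridine-3,5-dicarboxylate), L-proline (cat.), CH2Cl2, rt
Reagents that add atoms: none
Why: Organocatalytic three-component reductive alkylation, that is proline-mediated Knoevenagel condensation of the aldehyde with the acidic cyclic 1,3-dione followed by conjugate hydride transfer from the Hantzsch ester to the alkylidene dione, should stop at the mono-C-alkylated dione, which is isolated by acid–base extraction as its strongly acidic enol.

Step 6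
Reactants: 11 3-hydroxy-2-{[5,7-bis(benzyloxy)-2,2,6-trimethyl-4-oxochroman-8-yl]methyl}cyclobut-2-en-1-one
Product: 12 3-(benzyloxy)-2-{[5,7-bis(benzyloxy)-2,2,6-trimethyl-4-oxochroman-8-yl]methyl}cyclobut-2-en-1-one
Conditions: BnOH, PPh3, DIAD, THF, 0 °C to rt
Reagents that add atoms: benzyl alcohol OCc1ccccc1
Why: Mitsunobu alkylation of the vinylogous acid should take place on oxygen and so avoid the C-benzylation to a 2,2-disubstituted dione that benzyl halide and base would risk, and the two enol oxygens are equivalent, so only one vinylogous ester can form.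

Step 7
Reactants: 13 ethyl acetate
Product: 16 1-(triisopropylsilyloxy)prop-1-yne, via dibromo enolate 14 (not isolated), via lithium ynolate 15 (not isolated)
Conditions: CH2Br2, lithium 2,2,6,6-tetramethylpiperidide, THF, −78 °C; n-BuLi, −78 °C to rt; TIPSCl, −78 °C to rt
Reagents that add atoms: dibromomethane BrCBr; chlorotri(propan-2-yl)silane CC(C)[Si](Cl)(C(C)C)C(C)C
Why: Kowalski ester homologation, in which addition of LiCHBr2 to the ester and enolisation give the dibromo enolate, bromine–lithium exchange triggers a carbenoid 1,2-shift to the ynolate, and the bulky silyl chloride traps the ynolate on oxygen as the ynol silyl ether.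

Step 8
Reactants: 12 3-(benzyloxy)-2-{[5,7-bis(benzyloxy)-2,2,6-trimethyl-4-oxochroman-8-yl]methyl}cyclobut-2-en-1-one; 16 1-(triisopropylsilyloxy)prop-1-yne
Product: 21 5,7-bis(benzyloxy)-8-{[6-(benzyloxy)-4-hydroxy-3-methyl-2-(triisopropylsilyloxy)phenyl]methyl}-2,2,6-trimethylchroman-4-one, via vinylketene 17 (not isolated), via vinylcyclobutenone 18 (not isolated), via dienylketene 19 (not isolated), via cyclohexadienone 20 (not isolated)
Conditions: 16 (2.5 equiv), PhMe, 80 °C then 110 °C, sealed tube, Ar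
Reagents that add atoms: none
Why: Thermal 4π electrocyclic opening of the strained cyclobutenone 12 gives vinylketene 17, whose ketene C=C adds (2+2) to the electron-rich alkyne 16 to give the 4-vinylcyclobutenone 18; a second 4π opening to dienylketene 19 and 6π electrocyclisation give dienone 20, which tautomerises to phenol 21. This is the Danheiser benzannulation of cyclobutenones with siloxyalkynes (a resorcinol synthesis), used here with a less common 3-alkoxy partner. Ring A is closed by the thermal 6π electrocyclic ring closure, which re-forms the C4′–C5′ bond broken in the first opening, after the cycloaddition has made C3′–C4′ and C1′–C2′. No stereocentre is formed, and the quaternary carbon of racemic 18 is lost again on ring opening. The step needs a single regiochemistry in the (2+2) addition, and the polarity of the partners secures it: the electrophilic ketene carbonyl carbon bonds to the methyl-bearing, nucleophilic carbon of the siloxyalkyne, so the methyl group ends up between the new hydroxyl and the silyloxy group. The benzyl ethers and the chromanone ketone are spectators, and the excess of 16 should limit acylation of the product phenol by 17.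

Step 9
Reactants: 21 5,7-bis(benzyloxy)-8-{[6-(benzyloxy)-4-hydroxy-3-methyl-2-(triisopropylsilyloxy)phenyl]methyl}-2,2,6-trimethylchroman-4-one
Product: 22 5,7-bis(benzyloxy)-8-{[6-(benzyloxy)-2,4-dihydroxy-3-methylphenyl]methyl}-2,2,6-trimethylchroman-4-one
Conditions: TBAF, AcOH, THF, 0 °C
Reagents that add atoms: none
Why: Fluoride-induced cleavage of the aryl silyl ether is driven by Si–F bond formation, and buffering with acetic acid keeps the electron-rich ring from standing as an air-sensitive phenoxide while benzyl ethers and the ketone are untouched.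

Step 10
Reactants: 22 5,7-bis(benzyloxy)-8-{[6-(benzyloxy)-2,4-dihydroxy-3-methylphenyl]methyl}-2,2,6-trimethylchroman-4-one
Product: 23 5,7-bis(benzyloxy)-8-{[6-(benzyloxy)-2,4-dihydroxy-3-methyl-5-(2-methylpropanoyl)phenyl]methyl}-2,2,6-trimethylchroman-4-one
Conditions: (i-PrCO)2O (1.2 equiv), BF3·OEt2, CH2Cl2, 0 °C to rt; then K2CO3, MeOH, rt
Reagents that add atoms: isobutyric anhydride CC(C)C(=O)OC(=O)C(C)C
Why: Friedel–Crafts acylation (directly or by O-acylation and Fries shift) can only occur at C5′, the one unsubstituted carbon of the phloroglucinol-type ring A, which is activated by two hydroxyls and a benzyloxy group, whereas the chromanone ring is fully substituted, and the methanolysis wash should return any aryl ester to the phenol.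

Step 11
Reactants: 23 5,7-bis(benzyloxy)-8-{[6-(benzyloxy)-2,4-dihydroxy-3-methyl-5-(2-methylpropanoyl)phenyl]methyl}-2,2,6-trimethylchroman-4-one
Product: 24 5,7-dihydroxy-2,2,6-trimethyl-8-{[2,4,6-trihydroxy-3-methyl-5-(2-methylpropanoyl)phenyl]methyl}chroman-4-one (CNP0186856.0)
Conditions: H2 (1 atm), Pd/C, EtOAc–MeOH, rt
Reagents that add atoms: none
Why: Catalytic hydrogenolysis should remove the three benzyl aryl ethers under mild conditions that leave the hydrogen-bonded aryl ketones and the diarylmethane bridge unreduced.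

Compound list
1 | 2-methylphloroglucinol (2-methylbenzene-1,3,5-triol) | Cc1c(O)cc(O)cc1O | starting material
2 | 3-methylbut-2-enoic acid | CC(C)=CC(O)=O | starting material
3 | 3-methyl-1-(2,4,6-trihydroxy-3-methylphenyl)but-2-en-1-one | CC(C)=CC(=O)c1c(O)cc(O)c(C)c1O | intermediate
4 | 5,7-dihydroxy-2,2,6-trimethylchroman-4-one | Cc1c(O)cc2OC(C)(C)CC(=O)c2c1O | intermediate
5 | [(5,7-dihydroxy-2,2,6-trimethyl-4-oxochroman-8-yl)methylidene]dimethylammonium chloride | C[N+](C)=Cc1c(O)c(C)c(O)c2c1OC(C)(C)CC2=O.[Cl-] | intermediate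
6 | 5,7-dihydroxy-2,2,6-trimethyl-4-oxochromane-8-carbaldehyde | O=Cc1c(O)c(C)c(O)c2c1OC(C)(C)CC2=O | intermediate
7 | 5,7-bis(benzyloxy)-2,2,6-trimethyl-4-oxochromane-8-carbaldehyde | O=Cc1c(OCc2ccccc2)c(C)c(OCc2ccccc2)c2c1OC(C)(C)CC2=O | intermediate
8 | 3-ethoxycyclobut-2-en-1-one | CCOC1=CC(=O)C1 | starting material
9 | cyclobutane-1,3-dione | O=C1CC(=O)C1 | intermediate
10 | 2-{[5,7-bis(benzyloxy)-2,2,6-trimethyl-4-oxochroman-8-yl]methylidene}cyclobutane-1,3-dione | O=C1CC(=O)C1=Cc1c(OCc2ccccc2)c(C)c(OCc2ccccc2)c2c1OC(C)(C)CC2=O | intermediate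
11 | 3-hydroxy-2-{[5,7-bis(benzyloxy)-2,2,6-trimethyl-4-oxochroman-8-yl]methyl}cyclobut-2-en-1-one (enol of the 2-substituted cyclobutane-1,3-dione) | O=C1CC(O)=C1Cc1c(OCc2ccccc2)c(C)c(OCc2ccccc2)c2c1OC(C)(C)CC2=O | intermediate
12 | 3-(benzyloxy)-2-{[5,7-bis(benzyloxy)-2,2,6-trimethyl-4-oxochroman-8-yl]methyl}cyclobut-2-en-1-one | O=C1CC(OCc2ccccc2)=C1Cc1c(OCc2ccccc2)c(C)c(OCc2ccccc2)c2c1OC(C)(C)CC2=O | intermediate
13 | ethyl acetate | CCOC(C)=O | starting material
14 | lithium 1,1-dibromoprop-1-en-2-olate | CC([O-])=C(Br)Br.[Li+] | intermediate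
15 | lithium prop-1-yn-1-olate | CC#C[O-].[Li+] | intermediate
16 | 1-(triisopropylsilyloxy)prop-1-yne | CC#CO[Si](C(C)C)(C(C)C)C(C)C | intermediate
17 | 3-(benzyloxy)-2-{[5,7-bis(benzyloxy)-2,2,6-trimethyl-4-oxochroman-8-yl]methyl}buta-1,3-dien-1-one (vinylketene) | O=C=C(Cc1c(OCc2ccccc2)c(C)c(OCc2ccccc2)c2c1OC(C)(C)CC2=O)C(OCc1ccccc1)=C | intermediate
18 | 4-[1-(benzyloxy)ethenyl]-4-{[5,7-bis(benzyloxy)-2,2,6-trimethyl-4-oxochroman-8-yl]methyl}-2-methyl-3-(triisopropylsilyloxy)cyclobut-2-en-1-one (racemic) | CC1=C(O[Si](C(C)C)(C(C)C)C(C)C)C(Cc2c(OCc3ccccc3)c(C)c(OCc3ccccc3)c3c2OC(C)(C)CC3=O)(C(OCc2ccccc2)=C)C1=O | intermediate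
19 | (3E)-5-(benzyloxy)-4-{[5,7-bis(benzyloxy)-2,2,6-trimethyl-4-oxochroman-8-yl]methyl}-2-methyl-3-(triisopropylsilyloxy)hexa-1,3,5-trien-1-one (ketene and benzyloxyvinyl groups cis on the central double bond) | O=C=C(C)/C(O[Si](C(C)C)(C(C)C)C(C)C)=C(\C(OCc1ccccc1)=C)Cc1c(OCc2ccccc2)c(C)c(OCc2ccccc2)c2c1OC(C)(C)CC2=O | intermediate
20 | 5-(benzyloxy)-4-{[5,7-bis(benzyloxy)-2,2,6-trimethyl-4-oxochroman-8-yl]methyl}-2-methyl-3-(triisopropylsilyloxy)cyclohexa-2,4-dien-1-one | CC1=C(O[Si](C(C)C)(C(C)C)C(C)C)C(Cc2c(OCc3ccccc3)c(C)c(OCc3ccccc3)c3c2OC(C)(C)CC3=O)=C(OCc2ccccc2)CC1=O | intermediate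
21 | 5,7-bis(benzyloxy)-8-{[6-(benzyloxy)-4-hydroxy-3-methyl-2-(triisopropylsilyloxy)phenyl]methyl}-2,2,6-trimethylchroman-4-one | Cc1c(O[Si](C(C)C)(C(C)C)C(C)C)c(Cc2c(OCc3ccccc3)c(C)c(OCc3ccccc3)c3c2OC(C)(C)CC3=O)c(OCc2ccccc2)cc1O | intermediate
22 | 5,7-bis(benzyloxy)-8-{[6-(benzyloxy)-2,4-dihydroxy-3-methylphenyl]methyl}-2,2,6-trimethylchroman-4-one | Cc1c(O)c(Cc2c(OCc3ccccc3)c(C)c(OCc3ccccc3)c3c2OC(C)(C)CC3=O)c(OCc2ccccc2)cc1O | intermediate
23 | 5,7-bis(benzyloxy)-8-{[6-(benzyloxy)-2,4-dihydroxy-3-methyl-5-(2-methylpropanoyl)phenyl]methyl}-2,2,6-trimethylchroman-4-one | Cc1c(O)c(Cc2c(OCc3ccccc3)c(C)c(OCc3ccccc3)c3c2OC(C)(C)CC3=O)c(OCc2ccccc2)c(C(=O)C(C)C)c1O | intermediate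
24 | 5,7-dihydroxy-2,2,6-trimethyl-8-{[2,4,6-trihydroxy-3-methyl-5-(2-methylpropanoyl)phenyl]methyl}chroman-4-one (CNP0186856.0, achiral) | Cc1c(O)c(Cc2c(O)c(C)c(O)c3c2OC(C)(C)CC3=O)c(O)c(C(=O)C(C)C)c1O | target

Total step count: 11. Longest linear sequence: 9 steps (steps 1, 2, 3, 5, 6, 8, 9, 10, 11); steps 4 and 7 are side branches.

Steps most likely to fail

Step 8 (key step). The 4π opening of the donor-stabilised (vinylogous ester) cyclobutenone may be slow. In that case the thermal 1,3-silyl shift of the ynol ether to a silylketene, oligomerisation of the vinylketene, or O-acylation of the product phenol by the vinylketene could outrun the annulation. The fallback gives up the ring construction and joins a preformed ring A to the chromanone at the bridge. It sets out from aldehyde 7 and triol 1 and comes back to the route at target 24. Aldehyde 7 is reduced selectively (NaBH4, MeOH–THF, −20 °C, where the aldehyde should react before the hindered aryl ketone) to 5,7-bis(benzyloxy)-8-(hydroxymethyl)-2,2,6-trimethylchroman-4-one F1. Triol 1 is C-acylated (isobutyryl chloride, AlCl3, PhNO2–CH2Cl2) to 2-methyl-1-(2,4,6-trihydroxy-3-methylphenyl)propan-1-one F2. Acid-catalysed Friedel–Crafts benzylation (TsOH cat., MeCN, rt to 40 °C) of F2 at its only free ring carbon by the oxygen-stabilised benzylic cation from F1 should give 5,7-bis(benzyloxy)-2,2,6-trimethyl-8-{[2,4,6-trihydroxy-3-methyl-5-(2-methylpropanoyl)phenyl]methyl}chroman-4-one F3. Hydrogenolysis (H2, Pd/C) then gives 24.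

Step 5. Knoevenagel condensation on the di-ortho-substituted, electron-rich aldehyde may be sluggish while the sensitive four-membered dione self-condenses, or a second dione may add to the alkylidene intermediate before hydride transfer. The fallback builds the four-membered ring by ketene cycloaddition instead of alkylating it. It sets out from aldehyde 7 and comes back at dione 11. Reductive alkylation of Meldrum's acid (Hantzsch ester, L-proline, EtOH, rt) proceeds via 5-{[5,7-bis(benzyloxy)-2,2,6-trimethyl-4-oxochroman-8-yl]methylidene}-2,2-dimethyl-1,3-dioxane-4,6-dione F4 (not isolated) to 5-{[5,7-bis(benzyloxy)-2,2,6-trimethyl-4-oxochroman-8-yl]methyl}-2,2-dimethyl-1,3-dioxane-4,6-dione F5. Hydrolysis with decarboxylation (pyridine–H2O, reflux) gives 3-[5,7-bis(benzyloxy)-2,2,6-trimethyl-4-oxochroman-8-yl]propanoic acid F6. Oxalyl chloride with catalytic DMF gives 3-[5,7-bis(benzyloxy)-2,2,6-trimethyl-4-oxochroman-8-yl]propanoyl chloride F7. Dehydrochlorination with Et3N in the presence of ethoxyethyne (Et2O, 0 °C to rt) generates 3-[5,7-bis(benzyloxy)-2,2,6-trimethyl-4-oxochroman-8-yl]prop-1-en-1-one F8 (a ketene, not isolated). Its (2+2) cycloaddition gives racemic 4-{[5,7-bis(benzyloxy)-2,2,6-trimethyl-4-oxochroman-8-yl]methyl}-3-ethoxycyclobut-2-en-1-one F9. Hydrolysis of this vinylogous ester (2 M HCl, THF, rt) gives the dione in which the substituent sits between the two carbonyl groups, which is 11.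

Step 10. The Lewis acid may strip benzyl ethers (above all the 5-O-benzyl group peri to the chromanone carbonyl). O-acylation may compete with C-acylation, the anhydride–BF3 pair may acylate the carbon next to the chromanone ketone, or acid may cleave the diarylmethane bridge. The fallback changes the order and the acylation chemistry so that the acyl group is introduced on the free phloroglucinol by a nitrile. It sets out from diol 22 and comes back at target 24. Hydrogenolysis (H2, Pd/C, EtOAc–MeOH) gives 5,7-dihydroxy-2,2,6-trimethyl-8-[(2,4,6-trihydroxy-3-methylphenyl)methyl]chroman-4-one F10. Hoesch acylation (isobutyronitrile, ZnCl2, HCl, Et2O, 0 °C) at the only free aromatic carbon gives 1-(2,4,6-trihydroxy-3-methyl-5-{[5,7-dihydroxy-2,2,6-trimethyl-4-oxochroman-8-yl]methyl}phenyl)-2-methylpropan-1-iminium chloride F11. Hydrolysis in warm water gives 24 without any O-acylation.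

Further compounds
F1 | step 8 | 5,7-bis(benzyloxy)-8-(hydroxymethyl)-2,2,6-trimethylchroman-4-one | OCc1c(OCc2ccccc2)c(C)c(OCc2ccccc2)c2c1OC(C)(C)CC2=O
F2 | step 8 | 2-methyl-1-(2,4,6-trihydroxy-3-methylphenyl)propan-1-one | CC(C)C(=O)c1c(O)cc(O)c(C)c1O
F3 | step 8 | 5,7-bis(benzyloxy)-2,2,6-trimethyl-8-{[2,4,6-trihydroxy-3-methyl-5-(2-methylpropanoyl)phenyl]methyl}chroman-4-one | Cc1c(O)c(Cc2c(OCc3ccccc3)c(C)c(OCc3ccccc3)c3c2OC(C)(C)CC3=O)c(O)c(C(=O)C(C)C)c1O
F4 | step 5 | 5-{[5,7-bis(benzyloxy)-2,2,6-trimethyl-4-oxochroman-8-yl]methylidene}-2,2-dimethyl-1,3-dioxane-4,6-dione | CC1(C)OC(=O)C(=Cc2c(OCc3ccccc3)c(C)c(OCc3ccccc3)c3c2OC(C)(C)CC3=O)C(=O)O1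
F5 | step 5 | 5-{[5,7-bis(benzyloxy)-2,2,6-trimethyl-4-oxochroman-8-yl]methyl}-2,2-dimethyl-1,3-dioxane-4,6-dione | CC1(C)OC(=O)C(Cc2c(OCc3ccccc3)c(C)c(OCc3ccccc3)c3c2OC(C)(C)CC3=O)C(=O)O1
F6 | step 5 | 3-[5,7-bis(benzyloxy)-2,2,6-trimethyl-4-oxochroman-8-yl]propanoic acid | OC(=O)CCc1c(OCc2ccccc2)c(C)c(OCc2ccccc2)c2c1OC(C)(C)CC2=O
F7 | step 5 | 3-[5,7-bis(benzyloxy)-2,2,6-trimethyl-4-oxochroman-8-yl]propanoyl chloride | ClC(=O)CCc1c(OCc2ccccc2)c(C)c(OCc2ccccc2)c2c1OC(C)(C)CC2=O
F8 | step 5 | 3-[5,7-bis(benzyloxy)-2,2,6-trimethyl-4-oxochroman-8-yl]prop-1-en-1-one (ketene) | O=C=CCc1c(OCc2ccccc2)c(C)c(OCc2ccccc2)c2c1OC(C)(C)CC2=O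
F9 | step 5 | 4-{[5,7-bis(benzyloxy)-2,2,6-trimethyl-4-oxochroman-8-yl]methyl}-3-ethoxycyclobut-2-en-1-one (racemic) | CCOC1=CC(=O)C1Cc1c(OCc2ccccc2)c(C)c(OCc2ccccc2)c2c1OC(C)(C)CC2=O
F10 | step 10 | 5,7-dihydroxy-2,2,6-trimethyl-8-[(2,4,6-trihydroxy-3-methylphenyl)methyl]chroman-4-one | Cc1c(O)cc(O)c(Cc2c(O)c(C)c(O)c3c2OC(C)(C)CC3=O)c1O
F11 | step 10 | 1-(2,4,6-trihydroxy-3-methyl-5-{[5,7-dihydroxy-2,2,6-trimethyl-4-oxochroman-8-yl]methyl}phenyl)-2-methylpropan-1-iminium chloride | Cc1c(O)c(Cc2c(O)c(C)c(O)c3c2OC(C)(C)CC3=O)c(O)c(C(=[NH2+])C(C)C)c1O.[Cl-]
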